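## Retrosynthetic overview

- Target 31 ← late unmasking (β‑amino ester → acrylate; PMB, tert‑butyl and silyl groups off) ← Z‑selective Still–Gennari build‑up of the 4‑acetoxyangelate on the ring oxygen ← vinyl group and free secondary OH from Wittig opening of a bridged lactol.
- Bridged γ‑lactone 15 ← face‑selective ketone reduction, the axial alkoxide being captured by the axial methyl ester; acetic ester arm ← cyclopropanation/ring opening of a silyl enol ether; hydroxypropenyl arm ← enol triflate of an acetyl group plus hydroxymethyl Stille coupling.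
- Key disconnection: cyclohexene 8 ← catalytic enantioselective Diels–Alder reaction of diene 7 (ring CH2, C–OSi, CH, CH–OPMB) with (E)‑keto ester 3 (quaternary ring carbon and its CH neighbour). Both ring bonds between the two fragments, the quaternary carbon and three stereocentres form at once.
- Enabling feature: in the cyclohexane ring the carbinol carbon and the acyloxy carbon are 1,3‑related inside the segment CH2–CH(O)–CH–CH(O), a masked 1‑alkoxy‑3‑silyloxybutadiene. The other two ring carbons, C(CH3)(vinyl) and CH(hydroxypropenyl), carry groups that are trans on the ring and derive from CO2Me and acetyl, i.e. an (E)‑configured, doubly activated alkene.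
- Ring order: the cyclohexane ring (the only ring of the target) is formed in step 4; a temporary bridged lactone ring is closed in step 9 and opened in step 12.

Key step: step 4

Assumption: the (S)‑proline‑derived oxazaborolidinium ion is taken to leave open the face of the boron‑bound s‑cis enone 3 that leads to 8; should the antipode form, the (R)‑catalyst is used with nothing else changed.

Ring locants used in the names: C1 = quaternary carbon; C2 = CH2; C3 = carbon bearing the silyloxy (later acyloxy) oxygen; C4 = its neighbour that receives the acetic/acrylic arm; C5 = carbon bearing OPMB/OH; C6 = carbon bearing the acetyl (later hydroxypropenyl) group. α = ring face of the C1 methyl group, β = the opposite face. PMB = 4‑methoxybenzyl, TBS = tert‑butyldimethylsilyl, TMS = trimethylsilyl. Absolute configurations are those of the SMILES.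

## Route

Step 1
Reactants: 1 methylglyoxal (2‑oxopropanal, 40% in water); 2 methyl 2‑(triphenylphosphoranylidene)propanoate
Product: 3 methyl (E)‑2‑methyl‑4‑oxopent‑2‑enoate
Conditions: CH2Cl2/H2O, 0 °C → rt
Reagents that add atoms: none
Why: Wittig reaction of a stabilised ylide at the aldehyde (far more electrophilic than the ketone) should give the E‑alkene, with acetyl trans to the ester and therefore cis to the methyl group, the geometry the ring later needs.

Step 2
Reactants: 4 (E)‑4‑methoxybut‑3‑en‑2‑one; 5 4‑methoxybenzyl alcohol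
Product: 6 (E)‑4‑[(4‑methoxybenzyl)oxy]but‑3‑en‑2‑one
Conditions: pyridinium p‑toluenesulfonate (5 mol %), toluene, 80 °C, reduced pressure (MeOH removed)
Reagents that add atoms: none
Why: acid‑catalysed transetherification (addition–elimination at the β‑carbon of the vinylogous ester), driven by removal of methanol, should return the more stable E enol ether.

Step 3
Reactants: 6 (E)‑4‑[(4‑methoxybenzyl)oxy]but‑3‑en‑2‑one
Product: 7 (E)‑1‑[(4‑methoxybenzyl)oxy]‑3‑(tert‑butyldimethylsilyloxy)buta‑1,3‑diene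
Conditions: TBSOTf, Et3N, Et2O, 0 °C
Reagents that add atoms: tert‑butyldimethylsilyl trifluoromethanesulfonate, CC(C)(C)[Si](C)(C)OS(=O)(=O)C(F)(F)F
Why: soft enolisation of the methyl ketone with a silyl triflate and an amine (silyl enol ether formation) gives the 1‑alkoxy‑3‑silyloxydiene without touching the E enol ether.

Step 4
Reactants: 3 methyl (E)‑2‑methyl‑4‑oxopent‑2‑enoate; 7 (E)‑1‑[(4‑methoxybenzyl)oxy]‑3‑(tert‑butyldimethylsilyloxy)buta‑1,3‑diene
Product: 8 methyl 6α‑acetyl‑3‑(TBS‑oxy)‑5α‑(PMB‑oxy)‑1α‑methylcyclohex‑3‑ene‑1β‑carboxylate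
Conditions: (S)‑3,3‑diphenyl‑1‑(2‑methylphenyl)tetrahydro‑1H,3H‑pyrrolo[1,2‑c][1,3,2]oxazaborole + HNTf2 (20 mol % each), CH2Cl2, −78 → −40 °C; Et3N quench
Reagents that add atoms: none
Why: The boron Lewis acid binds the ketone of 3 (more basic than the ester) and the diene adds in an asynchronous, concerted Diels–Alder [4+2] cycloaddition, its nucleophilic CH2 terminus bonding to the methyl‑bearing β‑carbon and its alkoxy‑bearing terminus to the α‑carbon, so that both ring bonds between the fragments and the quaternary carbon form in one operation. The closest known reaction type is the oxazaborolidinium‑catalysed enantioselective Diels–Alder reaction of enones and fumarate‑type dienophiles with 1‑alkoxy‑3‑silyloxybutadienes. The cyclohexene ring is closed by this suprafacial [4π+2π] process through a six‑membered pericyclic transition state, no ring being present beforehand. The quaternary carbon and its CH neighbour are related by the retained E geometry of 3 (methyl cis to acetyl), the CH–OPMB carbon by the endo position of the boron‑bound acetyl group relative to the E enol ether (OPMB cis to acetyl), and the absolute configuration of all three by the chiral cation, which shields one face of the bound enone. The step needs regio‑, endo‑, face‑ and C=C‑over‑C=O selectivity: the 1,3‑donor pattern of 7 and the stronger ketone activation in 3 give matched polarisation, the E geometry puts the ester exo when the acetyl group is endo, and a methyl ketone is a poor heterodienophile. The product keeps a regiodefined silyl enol ether that steps 8 and 9 exploit.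

Step 5
Reactants: 8 methyl 6α‑acetyl‑3‑(TBS‑oxy)‑5α‑(PMB‑oxy)‑1α‑methylcyclohex‑3‑ene‑1β‑carboxylate
Product: 9 methyl 3‑(TBS‑oxy)‑5α‑(PMB‑oxy)‑1α‑methyl‑6α‑[1‑(trifluoromethylsulfonyloxy)vinyl]cyclohex‑3‑ene‑1β‑carboxylate
Conditions: KN(SiMe3)2, THF, −78 °C; PhNTf2, −78 → −20 °C (8 used directly after step 4)
Reagents that add atoms: N‑phenylbis(trifluoromethanesulfonimide), O=S(=O)(N(c1ccccc1)S(=O)(=O)C(F)(F)F)C(F)(F)F
Why: kinetic enolisation of the acetyl CH3 (more accessible than the ring methine, and on the side that cannot expel the β‑PMB‑oxy group) followed by O‑sulfonylation (enol triflate formation) fixes the ketone as a 1,1‑disubstituted enol triflate, after which the adjacent ring CH can no longer epimerise.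

Step 6
Reactants: 9 methyl 3‑(TBS‑oxy)‑5α‑(PMB‑oxy)‑1α‑methyl‑6α‑[1‑(trifluoromethylsulfonyloxy)vinyl]cyclohex‑3‑ene‑1β‑carboxylate
Product: 10 methyl 3‑(TBS‑oxy)‑6α‑(3‑hydroxyprop‑1‑en‑2‑yl)‑5α‑(PMB‑oxy)‑1α‑methylcyclohex‑3‑ene‑1β‑carboxylate
Conditions: Bu3SnCH2OH, Pd(PPh3)4 (5 mol %), LiCl, 1,4‑dioxane, 95 °C
Reagents that add atoms: (tributylstannyl)methanol, CCCC[Sn](CO)(CCCC)CCCC
Why: Stille coupling of the enol triflate with the hydroxymethylstannane (chloride‑assisted oxidative addition to zerovalent palladium, transmetalation, reductive elimination) places CH2OH on the alkene carbon and completes the 3‑hydroxyprop‑1‑en‑2‑yl group without touching a stereocentre.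

Step 7
Reactants: 10 methyl 3‑(TBS‑oxy)‑6α‑(3‑hydroxyprop‑1‑en‑2‑yl)‑5α‑(PMB‑oxy)‑1α‑methylcyclohex‑3‑ene‑1β‑carboxylate
Product: 11 methyl 3‑(TBS‑oxy)‑5α‑(PMB‑oxy)‑1α‑methyl‑6α‑[3‑(TBS‑oxy)prop‑1‑en‑2‑yl]cyclohex‑3‑ene‑1β‑carboxylate
Conditions: TBSCl, imidazole, DMF, 0 °C
Reagents that add atoms: tert‑butyldimethylsilyl chloride, CC(C)(C)[Si](C)(C)Cl
Why: silylation of the only free hydroxyl (primary, allylic) protects it for the carbenoid, base, hydride and acylation steps that follow.

Step 8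
Reactants: 11 methyl 3‑(TBS‑oxy)‑5α‑(PMB‑oxy)‑1α‑methyl‑6α‑[3‑(TBS‑oxy)prop‑1‑en‑2‑yl]cyclohex‑3‑ene‑1β‑carboxylate
Product: 13 methyl 4β‑(2‑tert‑butoxy‑2‑oxoethyl)‑5α‑(PMB‑oxy)‑1α‑methyl‑3‑oxo‑6α‑[3‑(TBS‑oxy)prop‑1‑en‑2‑yl]cyclohexane‑1β‑carboxylate, via siloxycyclopropane 12 (not isolated)
Conditions: N2CHCO2t‑Bu (slow addition), Rh2(OAc)4 (1 mol %), CH2Cl2, rt; then n‑Bu4NF/AcOH (1:1), THF, −20 °C
Reagents that add atoms: tert‑butyl diazoacetate, CC(C)(C)OC(=O)C=[N+]=[N-]
Why: carbenoid cyclopropanation of the electron‑rich silyl enol ether (far more nucleophilic than the 1,1‑disubstituted alkene) on the face anti to the allylic PMB‑oxy group, then fluoride‑triggered opening of the donor–acceptor cyclopropane under buffered conditions, is the known route from silyl enol ethers to γ‑keto esters; it places the acetic ester arm at C4 trans to OPMB, which is also the thermodynamically preferred arrangement at this epimerisable centre.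

Step 9
Reactants: 13 methyl 4β‑(2‑tert‑butoxy‑2‑oxoethyl)‑5α‑(PMB‑oxy)‑1α‑methyl‑3‑oxo‑6α‑[3‑(TBS‑oxy)prop‑1‑en‑2‑yl]cyclohexane‑1β‑carboxylate
Product: 15 bridged γ‑lactone (C3β–O–C(=O)–C1; 6‑oxabicyclo[3.2.1]octan‑7‑one core) carrying the 4β‑CH2CO2t‑Bu, 5α‑OPMB, 1α‑methyl and 6α‑[3‑(TBS‑oxy)prop‑1‑en‑2‑yl] groups, via hydroxy diester 14 (not isolated)
Conditions: LiBH(s‑Bu)3, THF, −78 °C → rt
Reagents that add atoms: none
Why: the bulky borohydride attacks the ketone from the equatorial direction, anti to the axial ester on C1 (bulky‑hydride reduction of a 2‑substituted cyclohexanone), giving the axial 3β‑alkoxide cis to the C4 arm; this alkoxide is 1,3‑diaxial to the methyl ester and should close the bridged γ‑lactone in preference to attack on the hindered, less electrophilic tert‑butyl ester.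

Step 10
Reactants: 15 bridged γ‑lactone with 4β‑CH2CO2t‑Bu arm
Product: 16 bridged γ‑lactone with 4β‑[1‑tert‑butoxy‑3‑(dimethylamino)‑1‑oxopropan‑2‑yl] arm (epimer mixture at the side‑chain carbon)
Conditions: LiN(i‑Pr)2, THF, −78 °C; Me2N=CH2 I, −78 → 0 °C
Reagents that add atoms: dimethylmethyleneiminium iodide, C=[N+](C)C.[I-]
Why: the tert‑butyl ester is the only enolisable carbonyl (the lactone α‑carbon is quaternary), so its lithium enolate undergoes a Mannich reaction to give the β‑dimethylamino ester, a masked acrylate that is inert to the hydride, ylide and phosphonate‑anion steps ahead; the new side‑chain centre is destroyed in step 17.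

Step 11
Reactants: 16 bridged γ‑lactone Mannich base
Product: 17 bridged lactol (hemiacetal carbon from the lactone carbonyl, anomer mixture)
Conditions: i‑Bu2AlH (1.5 equiv), CH2Cl2, −78 °C
Reagents that add atoms: none
Why: partial reduction of the strained γ‑lactone to the lactol through a stable aluminium hemiacetal at −78 °C is standard, and the hindered tert‑butyl ester should not react at this temperature.

Step 12
Reactants: 17 bridged lactol
Product: 19 tert‑butyl 3‑(dimethylamino)‑2‑[3β‑hydroxy‑5α‑(PMB‑oxy)‑1α‑methyl‑6α‑(3‑(TBS‑oxy)prop‑1‑en‑2‑yl)‑1β‑vinylcyclohexan‑4β‑yl]propanoate, via hydroxy aldehyde 18 (not isolated)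
Conditions: Ph3PCH3Br, KOt‑Bu, THF, 0 °C → rt
Reagents that add atoms: methyltriphenylphosphonium bromide, C[P+](c1ccccc1)(c1ccccc1)c1ccccc1.[Br-]
Why: under the basic conditions the lactol opens to the γ‑hydroxy aldehyde, whose non‑enolisable neopentyl aldehyde is methylenated (Wittig reaction); this creates the vinyl group on the quaternary carbon and frees the axial secondary alcohol in the same operation.

Step 13
Reactants: 20 ethyl 2‑[bis(2,2,2‑trifluoroethoxy)phosphoryl]propanoate (racemic)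
Product: 21 2‑[bis(2,2,2‑trifluoroethoxy)phosphoryl]propanoic acid (racemic)
Conditions: LiOH·H2O (1.05 equiv), THF/H2O, 0 °C; then HCl (aq) to pH 2
Reagents that add atoms: lithium hydroxide monohydrate, [Li+].[OH-].O
Why: saponification with one equivalent of hydroxide at 0 °C should cleave the carboxylic ethyl ester faster than the phosphonate esters and give the acid needed for acylation.

Step 14
Reactants: 22 (Z)‑but‑2‑ene‑1,4‑diyl diacetate
Product: 24 2‑oxoethyl acetate (acetoxyacetaldehyde; two equivalents), via ozonide 23 (not isolated)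
Conditions: O3, CH2Cl2, −78 °C; then Me2S, −78 °C → rt; used freshly
Reagents that add atoms: ozone, [O-][O+]=O
Why: ozonolysis of the symmetrical alkene with reductive work‑up gives two equivalents of the aldehyde, which is used at once because it oligomerises on standing.

Step 15
Reactants: 19 hydroxy vinyl Mannich base; 21 2‑[bis(2,2,2‑trifluoroethoxy)phosphoryl]propanoic acid
Product: 25 3β‑O‑{2‑[bis(2,2,2‑trifluoroethoxy)phosphoryl]propanoyl} ester of 19
Conditions: DCC, DMAP (cat.), CH2Cl2, 0 °C → rt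
Reagents that add atoms: none
Why: carbodiimide esterification (Steglich esterification) acylates the only free hydroxyl, the hindered axial alcohol, with a small acid whose α‑carbon is sp3, which avoids the Z→E isomerisation that direct acylation with an angelic‑type acid risks.

Step 16
Reactants: 25 phosphonopropanoate ester; 24 2‑oxoethyl acetate
Product: 26 3β‑O‑[(Z)‑4‑acetoxy‑2‑methylbut‑2‑enoyl] ester (side‑chain Mannich base, OPMB, OTBS and tert‑butyl ester retained)
Conditions: KN(SiMe3)2, 18‑crown‑6, THF, −78 °C; then 24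
Reagents that add atoms: none
Why: Still–Gennari olefination, in which the potassium anion of the bis(trifluoroethyl) phosphonate adds to the aldehyde and the adduct eliminates fast and irreversibly, should give the Z‑trisubstituted enoate (ester and CH2OAc cis), the geometry of the 4‑acetoxyangelate.

Step 17
Reactants: 26 3β‑O‑[(Z)‑4‑acetoxy‑2‑methylbut‑2‑enoyl] ester Mannich base
Product: 28 tert‑butyl 2‑[3β‑((Z)‑4‑acetoxy‑2‑methylbut‑2‑enoyloxy)‑5α‑(PMB‑oxy)‑1α‑methyl‑6α‑(3‑(TBS‑oxy)prop‑1‑en‑2‑yl)‑1β‑vinylcyclohexan‑4β‑yl]acrylate, via methiodide 27 (not isolated)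
Conditions: MeI, CH2Cl2, rt; then NaHCO3 (aq), rt
Reagents that add atoms: none
Why: N‑methylation of the Mannich base and mild‑base E1cB loss of trimethylamine (second half of the classical α‑methylenation) unmask the acrylate only after all nucleophile‑ and strong‑base steps are over, and the side‑chain stereocentre disappears.

Step 18
Reactants: 28 tert‑butyl acrylate with 5α‑OPMB
Product: 29 tert‑butyl 2‑[3β‑((Z)‑4‑acetoxy‑2‑methylbut‑2‑enoyloxy)‑5α‑hydroxy‑1α‑methyl‑6α‑(3‑(TBS‑oxy)prop‑1‑en‑2‑yl)‑1β‑vinylcyclohexan‑4β‑yl]acrylate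
Conditions: DDQ, CH2Cl2/pH 7 buffer, 0 °C
Reagents that add atoms: none
Why: oxidative cleavage of the 4‑methoxybenzyl ether by DDQ (hydride abstraction, hydrolysis of the oxocarbenium ion) frees the secondary alcohol without touching the esters, the silyl ether or the alkenes.

Step 19
Reactants: 29 tert‑butyl acrylate with 5α‑OH and primary OTBS
Product: 31 target acid, 2‑[3β‑((Z)‑4‑acetoxy‑2‑methylbut‑2‑enoyloxy)‑5α‑hydroxy‑6α‑(3‑hydroxyprop‑1‑en‑2‑yl)‑1α‑methyl‑1β‑vinylcyclohexan‑4β‑yl]acrylic acid, via silyl ester 30 (not isolated)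
Conditions: TMSOTf, 2,6‑lutidine, CH2Cl2, 0 °C; then HF·pyridine, THF, 0 °C → rt
Reagents that add atoms: none
Why: the silyl triflate converts the tert‑butyl ester into a silyl ester with loss of isobutene (and silylates the free alcohol) under non‑protic conditions that do not promote lactonisation, and buffered fluoride then removes all three silyl groups, so the γ‑hydroxy acid is never exposed to strong acid or base.

## Compound list

1 | methylglyoxal (2‑oxopropanal) | CC(=O)C=O | starting material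
2 | methyl 2‑(triphenylphosphoranylidene)propanoate | COC(=O)C(C)=P(c1ccccc1)(c1ccccc1)c1ccccc1 | starting material
3 | methyl (E)‑2‑methyl‑4‑oxopent‑2‑enoate | CC(=O)/C=C(\C)C(=O)OC | intermediate
4 | (E)‑4‑methoxybut‑3‑en‑2‑one | CO/C=C/C(C)=O | starting material
5 | 4‑methoxybenzyl alcohol | COc1ccc(CO)cc1 | starting material
6 | (E)‑4‑[(4‑methoxybenzyl)oxy]but‑3‑en‑2‑one | CC(=O)/C=C/OCc1ccc(OC)cc1 | intermediate
7 | (E)‑1‑[(4‑methoxybenzyl)oxy]‑3‑(tert‑butyldimethylsilyloxy)buta‑1,3‑diene | C=C(O[Si](C)(C)C(C)(C)C)/C=C/OCc1ccc(OC)cc1 | intermediate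
8 | methyl 6α‑acetyl‑3‑(TBS‑oxy)‑5α‑(PMB‑oxy)‑1α‑methylcyclohex‑3‑ene‑1β‑carboxylate | COC(=O)[C@@]1(C)CC(O[Si](C)(C)C(C)(C)C)=C[C@H](OCc2ccc(OC)cc2)[C@@H]1C(C)=O | intermediate
9 | enol triflate of 8 (6α‑[1‑(trifluoromethylsulfonyloxy)vinyl]) | COC(=O)[C@@]1(C)CC(O[Si](C)(C)C(C)(C)C)=C[C@H](OCc2ccc(OC)cc2)[C@@H]1C(=C)OS(=O)(=O)C(F)(F)F | intermediate
10 | allylic alcohol (6α‑(3‑hydroxyprop‑1‑en‑2‑yl)) | COC(=O)[C@@]1(C)CC(O[Si](C)(C)C(C)(C)C)=C[C@H](OCc2ccc(OC)cc2)[C@@H]1C(=C)CO | intermediate
11 | bis‑silyl compound (6α‑[3‑(TBS‑oxy)prop‑1‑en‑2‑yl]) | COC(=O)[C@@]1(C)CC(O[Si](C)(C)C(C)(C)C)=C[C@H](OCc2ccc(OC)cc2)[C@@H]1C(=C)CO[Si](C)(C)C(C)(C)C | intermediate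
12 | siloxycyclopropane (C3/C4 bridged on the β face by CHCO2t‑Bu, ester exo/endo mixture) | COC(=O)[C@@]1(C)C[C@@]2(O[Si](C)(C)C(C)(C)C)C(C(=O)OC(C)(C)C)[C@H]2[C@H](OCc3ccc(OC)cc3)[C@@H]1C(=C)CO[Si](C)(C)C(C)(C)C | intermediate
13 | keto diester (3‑oxo, 4β‑CH2CO2t‑Bu) | COC(=O)[C@@]1(C)CC(=O)[C@@H](CC(=O)OC(C)(C)C)[C@H](OCc2ccc(OC)cc2)[C@@H]1C(=C)CO[Si](C)(C)C(C)(C)C | intermediate
14 | hydroxy diester (3β‑OH, axial) | COC(=O)[C@@]1(C)C[C@@H](O)[C@@H](CC(=O)OC(C)(C)C)[C@H](OCc2ccc(OC)cc2)[C@@H]1C(=C)CO[Si](C)(C)C(C)(C)C | intermediate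
15 | bridged γ‑lactone (C3β–O–C(=O)–C1) with 4β‑CH2CO2t‑Bu | O=C2[C@@]1(C)C[C@@H](O2)[C@@H](CC(=O)OC(C)(C)C)[C@H](OCc3ccc(OC)cc3)[C@@H]1C(=C)CO[Si](C)(C)C(C)(C)C | intermediate
16 | bridged γ‑lactone Mannich base (side‑chain epimers) | O=C2[C@@]1(C)C[C@@H](O2)[C@@H](C(CN(C)C)C(=O)OC(C)(C)C)[C@H](OCc3ccc(OC)cc3)[C@@H]1C(=C)CO[Si](C)(C)C(C)(C)C | intermediate
17 | bridged lactol (anomers) | OC2[C@@]1(C)C[C@@H](O2)[C@@H](C(CN(C)C)C(=O)OC(C)(C)C)[C@H](OCc3ccc(OC)cc3)[C@@H]1C(=C)CO[Si](C)(C)C(C)(C)C | intermediate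
18 | hydroxy aldehyde (open form of 17) | O=C[C@@]1(C)C[C@@H](O)[C@@H](C(CN(C)C)C(=O)OC(C)(C)C)[C@H](OCc2ccc(OC)cc2)[C@@H]1C(=C)CO[Si](C)(C)C(C)(C)C | intermediate
19 | hydroxy vinyl Mannich base (1β‑vinyl, 3β‑OH) | C=C[C@@]1(C)C[C@@H](O)[C@@H](C(CN(C)C)C(=O)OC(C)(C)C)[C@H](OCc2ccc(OC)cc2)[C@@H]1C(=C)CO[Si](C)(C)C(C)(C)C | intermediate
20 | ethyl 2‑[bis(2,2,2‑trifluoroethoxy)phosphoryl]propanoate (racemic) | CCOC(=O)C(C)P(=O)(OCC(F)(F)F)OCC(F)(F)F | starting material
21 | 2‑[bis(2,2,2‑trifluoroethoxy)phosphoryl]propanoic acid (racemic) | CC(C(=O)O)P(=O)(OCC(F)(F)F)OCC(F)(F)F | intermediate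
22 | (Z)‑but‑2‑ene‑1,4‑diyl diacetate | CC(=O)OC/C=C\COC(C)=O | starting material
23 | 3,5‑bis(acetoxymethyl)‑1,2,4‑trioxolane (ozonide) | CC(=O)OCC1OOC(COC(C)=O)O1 | intermediate
24 | 2‑oxoethyl acetate (acetoxyacetaldehyde) | CC(=O)OCC=O | intermediate
25 | 3β‑O‑phosphonopropanoate of 19 (epimers at the phosphonate carbon) | C=C[C@@]1(C)C[C@@H](OC(=O)C(C)P(=O)(OCC(F)(F)F)OCC(F)(F)F)[C@@H](C(CN(C)C)C(=O)OC(C)(C)C)[C@H](OCc2ccc(OC)cc2)[C@@H]1C(=C)CO[Si](C)(C)C(C)(C)C | intermediate
26 | 3β‑O‑[(Z)‑4‑acetoxy‑2‑methylbut‑2‑enoyl] Mannich base | C=C[C@@]1(C)C[C@@H](OC(=O)/C(C)=C\COC(C)=O)[C@@H](C(CN(C)C)C(=O)OC(C)(C)C)[C@H](OCc2ccc(OC)cc2)[C@@H]1C(=C)CO[Si](C)(C)C(C)(C)C | intermediate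
27 | trimethylammonium iodide (methiodide) of 26 | C=C[C@@]1(C)C[C@@H](OC(=O)/C(C)=C\COC(C)=O)[C@@H](C(C[N+](C)(C)C)C(=O)OC(C)(C)C)[C@H](OCc2ccc(OC)cc2)[C@@H]1C(=C)CO[Si](C)(C)C(C)(C)C.[I-] | intermediate
28 | tert‑butyl acrylate with 5α‑OPMB and primary OTBS | C=C[C@@]1(C)C[C@@H](OC(=O)/C(C)=C\COC(C)=O)[C@@H](C(=C)C(=O)OC(C)(C)C)[C@H](OCc2ccc(OC)cc2)[C@@H]1C(=C)CO[Si](C)(C)C(C)(C)C | intermediate
29 | tert‑butyl acrylate with 5α‑OH and primary OTBS | C=C[C@@]1(C)C[C@@H](OC(=O)/C(C)=C\COC(C)=O)[C@@H](C(=C)C(=O)OC(C)(C)C)[C@H](O)[C@@H]1C(=C)CO[Si](C)(C)C(C)(C)C | intermediate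
30 | TMS ester / 5α‑OTMS ether / primary OTBS ether | C=C[C@@]1(C)C[C@@H](OC(=O)/C(C)=C\COC(C)=O)[C@@H](C(=C)C(=O)O[Si](C)(C)C)[C@H](O[Si](C)(C)C)[C@@H]1C(=C)CO[Si](C)(C)C(C)(C)C | intermediate
31 | target acid (1α‑methyl, 1β‑vinyl, 3β‑acyloxy, 4β‑acrylic acid, 5α‑OH, 6α‑hydroxypropenyl) | C=C[C@@]1(C)C[C@@H](OC(=O)/C(C)=C\COC(C)=O)[C@@H](C(=C)C(=O)O)[C@H](O)[C@@H]1C(=C)CO | target

## Step count and risks

Total step count: 19. Longest linear sequence: 16 steps (from 4 to 31 through steps 2–12 and 15–19).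

Steps most likely to fail:

1. Step 4 (key cycloaddition). The strongly Lewis‑acidic catalyst may desilylate the diene or ionise the allylic PMB‑oxy group of the product before the quench, and face or endo control may be incomplete with a dienophile that has to form a quaternary carbon. The fallback replaces catalyst control by auxiliary control and sets out from diene 7. Commercial dimethyl mesaconate is mono‑saponified at its less hindered ester (LiOH, 1 equiv, THF/H2O, 0 °C) to (E)‑4‑methoxy‑3‑methyl‑4‑oxobut‑2‑enoic acid F1. Pivaloyl chloride/Et3N converts it into the mixed pivalic anhydride F2, which acylates the lithium salt of (S)‑4‑benzyloxazolidin‑2‑one (n‑BuLi, THF, −78 °C) to give (S)‑4‑benzyl‑3‑[(E)‑4‑methoxy‑3‑methyl‑4‑oxobut‑2‑enoyl]oxazolidin‑2‑one F3. F3 and 7 are combined with Et2AlCl (1.4 equiv, CH2Cl2, −78 °C): the aluminium‑chelated s‑cis imide should be attacked on the face opposite the benzyl group, with the regio‑ and endo‑sense of step 4, to give the imide cycloadduct F4. LiSEt (THF, 0 °C) exchanges the auxiliary for the S‑ethyl thioester F5, and Me2CuLi (Et2O, −78 °C) converts F5 into methyl ketone 8, where the route is rejoined.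

2. Step 9 (reduction and lactonisation). If the ring reacts through the flipped chair, hydride is delivered to the other face and the equatorial alcohol results, which cannot reach the methyl ester. The fallback sets out from ketone 13 and uses that product instead of discarding it. The C3‑epimeric alcohol F6 is subjected to a Mitsunobu reaction with 4‑nitrobenzoic acid (PPh3, diisopropyl azodicarboxylate, toluene, 0 °C → rt), which inverts the carbinol centre and gives the axial 4‑nitrobenzoate F7. K2CO3/MeOH cleaves the benzoate, and the liberated axial alkoxide (14) closes onto the methyl ester to give lactone 15, where the route is rejoined.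

3. Step 6 (hydroxymethyl Stille coupling). Transfer of the hydroxymethyl group from tin may be slow, so that reduction or hydrolysis of the enol triflate competes. The fallback sets out from triflate 9. Palladium‑catalysed methoxycarbonylation (Pd(OAc)2, 1,3‑bis(diphenylphosphino)propane, CO 1 atm, MeOH, Et3N, DMF, 60 °C), a fast and general reaction of enol triflates, gives the acrylate diester F8. i‑Bu2AlH (2.2 equiv, CH2Cl2, −78 °C) should reduce the conjugated, unhindered acrylate ester to the allylic alcohol in preference to the neopentyl ester on the quaternary carbon and give 10, where the route is rejoined.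

Further compounds

F1 | step 4 | (E)‑4‑methoxy‑3‑methyl‑4‑oxobut‑2‑enoic acid | OC(=O)/C=C(\C)C(=O)OC
F2 | step 4 | mixed anhydride of F1 with pivalic acid | CC(C)(C)C(=O)OC(=O)/C=C(\C)C(=O)OC
F3 | step 4 | (S)‑4‑benzyl‑3‑[(E)‑4‑methoxy‑3‑methyl‑4‑oxobut‑2‑enoyl]oxazolidin‑2‑one | COC(=O)/C(C)=C/C(=O)N1C(=O)OC[C@@H]1Cc1ccccc1
F4 | step 4 | imide cycloadduct (analogue of 8 with the N‑acyl oxazolidinone in place of acetyl) | COC(=O)[C@@]1(C)CC(O[Si](C)(C)C(C)(C)C)=C[C@H](OCc2ccc(OC)cc2)[C@@H]1C(=O)N1C(=O)OC[C@@H]1Cc1ccccc1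
F5 | step 4 | S‑ethyl thioester analogue of 8 | COC(=O)[C@@]1(C)CC(O[Si](C)(C)C(C)(C)C)=C[C@H](OCc2ccc(OC)cc2)[C@@H]1C(=O)SCC
F6 | step 9 | C3 epimer of hydroxy diester 14 (3α‑OH, equatorial) | COC(=O)[C@@]1(C)C[C@H](O)[C@@H](CC(=O)OC(C)(C)C)[C@H](OCc2ccc(OC)cc2)[C@@H]1C(=C)CO[Si](C)(C)C(C)(C)C
F7 | step 9 | 3β‑(4‑nitrobenzoate) of hydroxy diester 14 | COC(=O)[C@@]1(C)C[C@@H](OC(=O)c2ccc(cc2)[N+](=O)[O-])[C@@H](CC(=O)OC(C)(C)C)[C@H](OCc2ccc(OC)cc2)[C@@H]1C(=C)CO[Si](C)(C)C(C)(C)C
F8 | step 6 | acrylate diester (6α‑[1‑(methoxycarbonyl)vinyl] analogue of 10) | COC(=O)[C@@]1(C)CC(O[Si](C)(C)C(C)(C)C)=C[C@H](OCc2ccc(OC)cc2)[C@@H]1C(=C)C(=O)OC
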